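**Retrosynthetic overview**

1. C8–prenyl bond: aromatic Claisen rearrangement of a 7-O-(1,1-dimethylallyl) ether; the C6 methyl blocks the other ortho carbon.
2. C2–aryl bond and the (S) centre: rhodium-catalysed enantioselective 1,4-addition of 4-methoxyphenylboronic acid to a chromone, i.e. dearomatisation of the flat pyranone ring C.
3. Ring C: Friedel–Crafts acylation joining the carbonyl carbon C4 to the aryl carbon C4a of an (E)-3-aryloxyacrylic acid. It is run at the chromone oxidation level, where there is no stereocentre and no β-elimination or benzylic ionisation. O1 is put on ring A by C–H borylation/oxidation of 2,6-dimethoxytoluene.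
4. Enabling feature: ring A is a methylphloroglucinol with O1 para to the C6 methyl. In the O1 aryl ether, C4a and C8 are therefore equivalent, and each lies ortho/para to O1, O5 and O7. Closure can give only one regioisomer and leaves O5 chelated to C4=O, O7 free and C8 as the only nucleophilic ring carbon.
5. Ring order: ring A (bought, then oxygenated), ring C (key step), ring B attached together with the stereocentre, prenyl last.

Key step: step 3

Remark: all building blocks, including the allyl carbonate of step 5, are taken as purchasable. The sense of induction in step 6 is assigned by analogy with additions to cyclic enones and would be confirmed on a test scale.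

**Route**

Step 1
Reactants: 1 2,6-dimethoxytoluene; 2 bis(pinacolato)diboron
Product: 4 3,5-dimethoxy-4-methylphenol, via aryl pinacol boronate 3 (not isolated)
Conditions: [Ir(OMe)(cod)]2 (1.5 mol%), 4,4'-di-tert-butyl-2,2'-bipyridine (3 mol%), 2 (0.6 equiv), THF, 80 °C; then KHSO5 (as 2KHSO5·KHSO4·K2SO4), acetone/H2O, 0 °C to rt
Reagents that add atoms: bis(pinacolato)diboron 2, CC1(C)OB(OC1(C)C)B1OC(C)(C)C(C)(C)O1 (boryl group of 3); potassium peroxymonosulfate, [K+].[O-]S(=O)(=O)OO (oxygen atom of 4)
Why: Iridium-catalysed C–H borylation is sterically controlled and should take the only C–H without an ortho substituent (para to the methyl), and the aryl boronate is oxidised to the phenol in the same flask (borylation/oxidation sequence).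

Step 2
Reactants: 4 3,5-dimethoxy-4-methylphenol; 5 ethyl propiolate
Product: 7 (2E)-3-(3,5-dimethoxy-4-methylphenoxy)prop-2-enoic acid, via ethyl ester 6 (not isolated)
Conditions: 5 (1.1 equiv), DABCO (10 mol%), THF, 0 °C to rt; then LiOH (3 equiv), THF/H2O, rt; then 1 M HCl
Reagents that add atoms: ethyl propiolate 5, C#CC(=O)OCC; lithium hydroxide, [Li+].[OH-] (one carboxyl oxygen)
Why: Amine-catalysed oxa-Michael addition of the phenol to the ynoate should give the (E)-β-aryloxyacrylate, and saponification of the ester then releases the acid.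

Step 3
Reactants: 7 (2E)-3-(3,5-dimethoxy-4-methylphenoxy)prop-2-enoic acid
Product: 8 5,7-dimethoxy-6-methyl-4H-chromen-4-one
Conditions: P4O10 in MeSO3H (7.7 wt%), 50 °C
Reagents that add atoms: none
Why: P4O10/MeSO3H converts the acid into a mixed anhydride/acylium ion, and reversible protonation of the enol ether lowers the C2=C3 bond order so that the E acid equilibrates with the Z isomer that can reach the ring; the acylium carbon C4 is then attacked by C4a in an intramolecular Friedel–Crafts acylation and loss of the proton gives the chromone. The closest known reaction type is the acid-mediated cyclisation of 3-aryloxyacrylic acids to chromones. Ring C closes as a six-membered ring by electrophilic aromatic substitution, exo with respect to the acylium C≡O and with the attacked C4a=C8a bond inside the new ring. No stereocentre is formed. The selectivity needed is regiochemical and is secured by the local mirror symmetry of the 3,5-dimethoxy-4-methylphenoxy ring: both carbons ortho to O1 are equivalent and each is ortho/para to two further oxygens, so only one chromone can form. The product is protonated on the pyranone carbonyl in the medium, which should prevent further acylation.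

Step 4
Reactants: 8 5,7-dimethoxy-6-methyl-4H-chromen-4-one
Product: 9 5,7-dihydroxy-6-methyl-4H-chromen-4-one
Conditions: BBr3 (5 equiv), CH2Cl2, −78 °C to rt; then H2O
Reagents that add atoms: none
Why: Lewis acid-mediated aryl methyl ether cleavage (BBr3 demethylation) should remove both methyl groups, the 5-OMe assisted by chelation to the C4 carbonyl, while the chromone core is inert.

Step 5
Reactants: 9 5,7-dihydroxy-6-methyl-4H-chromen-4-one; 10 tert-butyl 2-methylbut-3-en-2-yl carbonate
Product: 11 5-hydroxy-6-methyl-7-[(2-methylbut-3-en-2-yl)oxy]-4H-chromen-4-one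
Conditions: Pd(PPh3)4 (5 mol%), 10 (1.2 equiv), THF, 0 °C to rt
Reagents that add atoms: tert-butyl 2-methylbut-3-en-2-yl carbonate 10, C=CC(C)(C)OC(=O)OC(C)(C)C
Why: Tsuji–Trost-type O-allylation, in which zerovalent palladium ionises the carbonate with loss of CO2, the tert-butoxide deprotonates the more acidic, non-chelated 7-OH, and the phenoxide attacks the more substituted terminus of the π-(1,1-dimethylallyl)palladium to give the tertiary ether under kinetic control.

Step 6
Reactants: 11 5-hydroxy-6-methyl-7-[(2-methylbut-3-en-2-yl)oxy]-4H-chromen-4-one; 12 4-methoxyphenylboronic acid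
Product: 13 (2S)-5-hydroxy-2-(4-methoxyphenyl)-6-methyl-7-[(2-methylbut-3-en-2-yl)oxy]-2,3-dihydro-4H-chromen-4-one
Conditions: [Rh(OH)(cod)]2 (1.5 mol%), (S)-MeO-F12-BIPHEP [(S)-6,6'-dimethoxybiphenyl-2,2'-diyl bisphosphine with 3,4,5-trifluorophenyl groups on phosphorus] (3.3 mol%), 12 (3 equiv), toluene/H2O (10:1), 30 °C
Reagents that add atoms: 4-methoxyphenylboronic acid 12, COc1ccc(B(O)O)cc1
Why: Rhodium-catalysed asymmetric 1,4-addition of the arylboronic acid (Hayashi–Miyaura reaction), in which aryl-rhodium adds to C2 of the chromone and the rhodium enolate is protonated by water; the C2 stereocentre is set by the (S)-biaryl bisphosphine, expected to deliver the aryl group to the Re face of C2 as in additions to cyclic enones, and the base-free conditions should keep ring C closed.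

Step 7
Reactants: 13 (2S)-5-hydroxy-2-(4-methoxyphenyl)-6-methyl-7-[(2-methylbut-3-en-2-yl)oxy]-2,3-dihydro-4H-chromen-4-one
Product: 14 (2S)-5,7-dihydroxy-2-(4-methoxyphenyl)-6-methyl-8-(3-methylbut-2-en-1-yl)-2,3-dihydro-4H-chromen-4-one
Conditions: Eu(fod)3 (10 mol%), CHCl3, 60 °C
Reagents that add atoms: none
Why: Aromatic Claisen rearrangement ([3,3]-sigmatropic shift) of the 1,1-dimethylallyl aryl ether should deliver the linear prenyl group to C8, the only unsubstituted ortho carbon (C6 carries the methyl), with tautomerisation restoring the 7-OH, and the neutral conditions do not touch C2.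

**Compound list**

1 | 2,6-dimethoxytoluene | COc1cccc(OC)c1C | starting material
2 | bis(pinacolato)diboron | CC1(C)OB(OC1(C)C)B1OC(C)(C)C(C)(C)O1 | starting material
3 | 2-(3,5-dimethoxy-4-methylphenyl)-4,4,5,5-tetramethyl-1,3,2-dioxaborolane | COc1cc(B2OC(C)(C)C(C)(C)O2)cc(OC)c1C | intermediate
4 | 3,5-dimethoxy-4-methylphenol | COc1cc(O)cc(OC)c1C | intermediate
5 | ethyl propiolate | C#CC(=O)OCC | starting material
6 | ethyl (2E)-3-(3,5-dimethoxy-4-methylphenoxy)prop-2-enoate | CCOC(=O)/C=C/Oc1cc(OC)c(C)c(OC)c1 | intermediate
7 | (2E)-3-(3,5-dimethoxy-4-methylphenoxy)prop-2-enoic acid | OC(=O)/C=C/Oc1cc(OC)c(C)c(OC)c1 | intermediate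
8 | 5,7-dimethoxy-6-methyl-4H-chromen-4-one | COc1cc2occc(=O)c2c(OC)c1C | intermediate
9 | 5,7-dihydroxy-6-methyl-4H-chromen-4-one | Cc1c(O)cc2occc(=O)c2c1O | intermediate
10 | tert-butyl 2-methylbut-3-en-2-yl carbonate | C=CC(C)(C)OC(=O)OC(C)(C)C | starting material
11 | 5-hydroxy-6-methyl-7-[(2-methylbut-3-en-2-yl)oxy]-4H-chromen-4-one | Cc1c(OC(C)(C)C=C)cc2occc(=O)c2c1O | intermediate
12 | 4-methoxyphenylboronic acid | COc1ccc(B(O)O)cc1 | starting material
13 | (2S)-5-hydroxy-2-(4-methoxyphenyl)-6-methyl-7-[(2-methylbut-3-en-2-yl)oxy]-2,3-dihydro-4H-chromen-4-one | COc1ccc([C@@H]2CC(=O)c3c(O)c(C)c(OC(C)(C)C=C)cc3O2)cc1 | intermediate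
14 | (2S)-5,7-dihydroxy-2-(4-methoxyphenyl)-6-methyl-8-(3-methylbut-2-en-1-yl)-2,3-dihydro-4H-chromen-4-one | COc1ccc([C@@H]2CC(=O)c3c(O)c(C)c(O)c(CC=C(C)C)c3O2)cc1 | target

**Step count and risks**

Total step count: 7. Longest linear sequence: 7 steps (1 to 14).

Steps most likely to fail:

Step 6. Aryl transfer to the electron-rich 5-hydroxy-7-alkoxychromone may be slow, so that protodeboronation consumes the boronic acid. The rhodium enolate may also undergo β-oxygen elimination, so that ring C opens and recloses without control and the ee erodes, or the facial selectivity may simply be insufficient. Fallback: the stereocentre is set earlier, on the unprotected chromone, with a different catalyst class. It sets out from 9: conjugate addition of 12 with Pd(OCOCF3)2 and (R)-t-BuPyOX (the enantiomer expected to give Re-face delivery, to be confirmed), NH4PF6, H2O, ClCH2CH2Cl, 60 °C should give (2S)-5,7-dihydroxy-2-(4-methoxyphenyl)-6-methyl-2,3-dihydro-4H-chromen-4-one F1. This divalent palladium catalyst cannot be used on 11 because of its terminal alkene. O-Allylation of the 7-OH of F1 with 10 and Pd(PPh3)4 in THF, as in step 5, then returns to the route at 13.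

Step 5. The tertiary allyl ether of an acidic phenol can be re-ionised by zerovalent palladium and equilibrate to the linear O-prenyl ether, and C-allylation at C8 may compete. Fallback: classical propargylation and semihydrogenation, which is safe at this achiral, base-stable stage. It sets out from 9: 3-chloro-3-methylbut-1-yne, K2CO3, KI, acetone, 60 °C should give 5-hydroxy-6-methyl-7-[(2-methylbut-3-yn-2-yl)oxy]-4H-chromen-4-one F2. H2 (1 atm) over Pd/CaCO3 poisoned with Pb(OAc)2, quinoline, EtOAc, rt then reduces the alkyne to the alkene and returns to the route at 11.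

Step 7. The tertiary allylic ether may ionise instead of rearranging, losing the C5 unit. The new ortho-prenylphenol may cyclise onto the 7-OH, and heating the flavanone may open ring C and erode the ee. Fallback: the rearrangement is moved in front of the stereocentre. It sets out from 11: heating in N,N-diethylaniline at 180 °C should give 5,7-dihydroxy-6-methyl-8-(3-methylbut-2-en-1-yl)-4H-chromen-4-one F3. Chloromethyl methyl ether and i-Pr2NEt in CH2Cl2 at 0 °C should cap the non-chelated 7-OH as 5-hydroxy-7-(methoxymethoxy)-6-methyl-8-(3-methylbut-2-en-1-yl)-4H-chromen-4-one F4. Addition of 12 under the conditions of step 6 should give (2S)-5-hydroxy-7-(methoxymethoxy)-2-(4-methoxyphenyl)-6-methyl-8-(3-methylbut-2-en-1-yl)-2,3-dihydro-4H-chromen-4-one F5. HCl (3 M) in MeOH at 40 °C then removes the acetal and returns to the route at 14.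

**Further compounds**

F1 | step 6 | (2S)-5,7-dihydroxy-2-(4-methoxyphenyl)-6-methyl-2,3-dihydro-4H-chromen-4-one | COc1ccc([C@@H]2CC(=O)c3c(O)c(C)c(O)cc3O2)cc1
F2 | step 5 | 5-hydroxy-6-methyl-7-[(2-methylbut-3-yn-2-yl)oxy]-4H-chromen-4-one | Cc1c(OC(C)(C)C#C)cc2occc(=O)c2c1O
F3 | step 7 | 5,7-dihydroxy-6-methyl-8-(3-methylbut-2-en-1-yl)-4H-chromen-4-one | Cc1c(O)c(CC=C(C)C)c2occc(=O)c2c1O
F4 | step 7 | 5-hydroxy-7-(methoxymethoxy)-6-methyl-8-(3-methylbut-2-en-1-yl)-4H-chromen-4-one | Cc1c(OCOC)c(CC=C(C)C)c2occc(=O)c2c1O
F5 | step 7 | (2S)-5-hydroxy-7-(methoxymethoxy)-2-(4-methoxyphenyl)-6-methyl-8-(3-methylbut-2-en-1-yl)-2,3-dihydro-4H-chromen-4-one | COc1ccc([C@@H]2CC(=O)c3c(O)c(C)c(OCOC)c(CC=C(C)C)c3O2)cc1
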